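**Retrosynthetic overview**
- The only ring, the 5,6-dihydropyran-2-one, is closed in the last step. An acyclic C26 chain ending in a 3,5-dihydroxy ester lactonises O5 onto C1, then loses the C3 oxygen as a transient trifluoroacetate to give the cis C2=C3 bond. This mirrors acyl release and dehydration on a polyketide synthase.
- The C7 hydroxyl (Narasaka–Prasad reduction) and the C9 hydroxyl (boronate oxa-Michael addition) are relayed from the C11 hydroxyl across an E-enone. The C8=C9 bond comes from cross-metathesis of a vinyl ketone (C1 to C8) with a homoallylic 1,5-diol (C9 to C26).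
- The vinyl ketone comes from the commercial atorvastatin side-chain nitrile, which supplies C1 to C7, the C5 stereocentre and the sacrificial C3 oxygen. The diol comes from dodecanal by allylboration (C15), then hydroformylation and a second allylboration (C11) run in one pot.
- Ring order: there is no carbocycle; the lactone is the single ring and is formed in step 9.

Assumption: the target is taken exactly as drawn, (6S)-6-[(2R,4R,6R,10S)-2,4,6,10-tetrahydroxyhenicosyl]-5,6-dihydro-2H-pyran-2-one, with chain atoms called C1 (lactone carbonyl) to C26; both enantiomers of B-allyldiisopinocampheylborane are bought as 1 M solutions.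

Step 1
Reactants: 1 dodecanal
Product: 3 (4S)-pentadec-1-en-4-ol, via borinate ester 2 (not isolated)
Conditions: (+)-Ipc2B(allyl) (from (−)-α-pinene, 1.2 equiv), Et2O, −78 °C; then 3 M NaOH, 30% H2O2, 0 °C to rt
Reagents that add atoms: (+)-B-allyldiisopinocampheylborane, C=CCB([C@H]1C[C@H]2C[C@@H]([C@@H]1C)C2(C)C)[C@H]1C[C@H]2C[C@@H]([C@@H]1C)C2(C)C
Why: Brown asymmetric allylboration through a chair Zimmerman–Traxler transition state, in which the (−)-α-pinene-derived reagent delivers allyl to the Re face of the aldehyde and so sets 4S (C15 of the target).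

Step 2
Reactants: 3 (4S)-pentadec-1-en-4-ol
Product: 7 (4R,8S)-nonadec-1-ene-4,8-diol, via open hydroxy aldehyde 4 (not isolated), via lactol 5 (not isolated), via borinate ester 6 (not isolated)
Conditions: one pot: Rh(acac)(CO)2 (1 mol %), BIPHEPHOS (2 mol %), CO/H2 (1:1, 10 bar), THF, 60 °C; vent, Ar purge, dilute with Et2O; (−)-Ipc2B(allyl) (from (+)-α-pinene, 2.2 equiv), −78 °C to 0 °C; then 3 M NaOH, 30% H2O2
Reagents that add atoms: carbon monoxide, [C-]#[O+]; (−)-B-allyldiisopinocampheylborane, C=CCB([C@@H]1C[C@@H]2C[C@H]([C@H]1C)C2(C)C)[C@@H]1C[C@@H]2C[C@H]([C@H]1C)C2(C)C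
Why: Linear-selective rhodium/bisphosphite hydroformylation of the terminal alkene gives δ-hydroxy aldehyde 4, which rests as lactol 5, and after the syngas is vented the (+)-α-pinene-derived allylborane traps the open-chain tautomer in a Brown asymmetric allylboration on the Si face under reagent control, which sets 4R (C11 of the target) without touching C15.

Step 3
Reactants: 8 tert-butyl 2-[(4R,6R)-6-(cyanomethyl)-2,2-dimethyl-1,3-dioxan-4-yl]acetate
Product: 10 tert-butyl 2-[(4R,6S)-2,2-dimethyl-6-(2-oxoethyl)-1,3-dioxan-4-yl]acetate, via N-aluminio imine 9 (not isolated)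
Conditions: i-Bu2AlH (1.15 equiv), toluene, −78 °C, 1 h; then MeOH, 10% aq. citric acid, 0 °C
Reagents that add atoms: water, O
Why: Nitrile-to-aldehyde half-reduction, in which hydride transfer stops at the N-aluminio imine that is hydrolysed on work-up, while the hindered tert-butyl ester reacts much more slowly at −78 °C and no stereocentre is touched.

Step 4
Reactants: 10 tert-butyl 2-[(4R,6S)-2,2-dimethyl-6-(2-oxoethyl)-1,3-dioxan-4-yl]acetate
Product: 12 tert-butyl 2-[(4R,6R)-6-(2-hydroxybut-3-en-1-yl)-2,2-dimethyl-1,3-dioxan-4-yl]acetate, via magnesium alkoxide 11 (not isolated)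
Conditions: CH2=CHMgBr (1.2 equiv), THF, −78 °C; sat. aq. NH4Cl
Reagents that add atoms: vinylmagnesium bromide, C=C[Mg]Br
Why: Grignard 1,2-addition to the aldehyde at −78 °C spares the tert-butyl ester; the new carbinol centre forms unselectively and is erased in step 5.

Step 5
Reactants: 12 tert-butyl 2-[(4R,6R)-6-(2-hydroxybut-3-en-1-yl)-2,2-dimethyl-1,3-dioxan-4-yl]acetate
Product: 13 tert-butyl 2-[(4R,6S)-2,2-dimethyl-6-(2-oxobut-3-en-1-yl)-1,3-dioxan-4-yl]acetate
Conditions: Dess–Martin periodinane (1.3 equiv), NaHCO3, CH2Cl2, 0 °C to rt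
Reagents that add atoms: none
Why: Buffered Dess–Martin oxidation converts both carbinol epimers into one vinyl ketone without harming the acetonide.

Step 6
Reactants: 7 (4R,8S)-nonadec-1-ene-4,8-diol; 13 tert-butyl 2-[(4R,6S)-2,2-dimethyl-6-(2-oxobut-3-en-1-yl)-1,3-dioxan-4-yl]acetate (1.5 equiv)
Product: 14 tert-butyl 2-[(4R,6S)-6-[(3E,6R,10S)-6,10-dihydroxy-2-oxohenicos-3-en-1-yl]-2,2-dimethyl-1,3-dioxan-4-yl]acetate
Conditions: second-generation Hoveyda–Grubbs catalyst RuCl2(H2IMes)(=CH-C6H4-2-O-iPr) (5 mol %), CH2Cl2, 40 °C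
Reagents that add atoms: none
Why: Olefin cross-metathesis between a fast-reacting homoallylic alcohol and an electron-poor vinyl ketone that does not homodimerise gives the E-enone (C8=C9) selectively, free hydroxyls are tolerated and no stereocentre is created.

Step 7
Reactants: 14 tert-butyl 2-[(4R,6S)-6-[(3E,6R,10S)-6,10-dihydroxy-2-oxohenicos-3-en-1-yl]-2,2-dimethyl-1,3-dioxan-4-yl]acetate
Product: 16 tert-butyl 2-[(4R,6S)-2,2-dimethyl-6-[(4R,6R,10S)-4,6,10-trihydroxy-2-oxohenicosyl]-1,3-dioxan-4-yl]acetate, via cyclic phenylboronate 15 (not isolated)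
Conditions: PhB(OH)2 (2.5 equiv), quinuclidine (20 mol %), N,N'-bis[3,5-bis(trifluoromethyl)phenyl]thiourea (20 mol %), 4 Å MS, toluene, 40 °C; then 30% H2O2, aq. NaHCO3, 0 °C
Reagents that add atoms: phenylboronic acid, OB(O)c1ccccc1
Why: Boronic acid-mediated intramolecular oxa-Michael addition, in which the C11–O–B(Ph)–OH hemiester delivers its boron-bound oxygen to C9 through a chair six-membered transition state with both substituents equatorial and so sets C9 (R) syn to C11, the oxidative work-up then freeing the diol.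

Step 8
Reactants: 16 tert-butyl 2-[(4R,6S)-2,2-dimethyl-6-[(4R,6R,10S)-4,6,10-trihydroxy-2-oxohenicosyl]-1,3-dioxan-4-yl]acetate
Product: 18 tert-butyl 2-[(4R,6R)-2,2-dimethyl-6-[(2R,4R,6R,10S)-2,4,6,10-tetrahydroxyhenicosyl]-1,3-dioxan-4-yl]acetate, via diethylboron chelate 17 (not isolated)
Conditions: Et2BOMe (2.5 equiv), THF/MeOH (4:1), −78 °C; NaBH4 (1.5 equiv), −78 °C; AcOH, then MeOH co-evaporation
Reagents that add atoms: none
Why: Narasaka–Prasad reduction, in which the C9 O–BEt2 chelate locks the β-hydroxy ketone in a half-chair and external hydride attacks axially to set C7 (R) syn to C9, which completes the all-syn C5/C7/C9/C11 array.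

Step 9
Reactants: 18 tert-butyl 2-[(4R,6R)-2,2-dimethyl-6-[(2R,4R,6R,10S)-2,4,6,10-tetrahydroxyhenicosyl]-1,3-dioxan-4-yl]acetate
Product: 23 (6S)-6-[(2R,4R,6R,10S)-2,4,6,10-tetrahydroxyhenicosyl]-5,6-dihydro-2H-pyran-2-one, via hexahydroxy acid 19 (not isolated), via hydroxy lactone 20 (not isolated), via pentakis-trifluoroacetate 21 (not isolated), via tetrakis-trifluoroacetate 22 (not isolated)
Conditions: one pot: TFA/H2O (9:1), rt, then concentrate and TFA/CH2Cl2 (1:4), rt, concentrate (toluene); TFAA (8 equiv), pyridine (10 equiv), CH2Cl2, −20 °C, then Et3N (6 equiv), 0 °C; then MeOH, NaHCO3, 0 °C, 30 min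
Reagents that add atoms: none
Why: Proposed new method: aqueous TFA unmasks the 3,5-diol and the acid so that the C5 hydroxyl closes the δ-lactone onto C1 as in thioesterase release, exhaustive O-trifluoroacetylation then makes only the C3 oxygen a leaving group next to acidic α-protons so that Et3N effects E1cB loss of trifluoroacetate to the ring-locked cis C2=C3 bond while O7 stays acylated and cannot add to C3, and mild methanolysis removes the four remaining labile trifluoroacetates; the closest known reaction types are acid lactonisation of statin tert-butyl ester acetonides and TFAA/amine dehydration of aldols, no stereocentre is created and the C3 centre is deliberately destroyed.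

**Compound list**
1 | dodecanal | CCCCCCCCCCCC=O | starting material
2 | (4S)-pentadec-1-en-4-yl diisopinocampheylborinate (Ipc groups of the (+)-isopinocampheol series) | CCCCCCCCCCC[C@H](OB([C@H]1C[C@H]2C[C@@H]([C@@H]1C)C2(C)C)[C@H]1C[C@H]2C[C@@H]([C@@H]1C)C2(C)C)CC=C | intermediate
3 | (4S)-pentadec-1-en-4-ol | CCCCCCCCCCC[C@H](O)CC=C | intermediate
4 | (5S)-5-hydroxyhexadecanal | CCCCCCCCCCC[C@H](O)CCCC=O | intermediate
5 | (6S)-6-undecyltetrahydro-2H-pyran-2-ol (both anomers) | CCCCCCCCCCC[C@H]1CCCC(O)O1 | intermediate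
6 | (4R,8S)-8-hydroxynonadec-1-en-4-yl diisopinocampheylborinate (Ipc groups of the (−)-isopinocampheol series) | CCCCCCCCCCC[C@H](O)CCC[C@@H](OB([C@@H]1C[C@@H]2C[C@H]([C@H]1C)C2(C)C)[C@@H]1C[C@@H]2C[C@H]([C@H]1C)C2(C)C)CC=C | intermediate
7 | (4R,8S)-nonadec-1-ene-4,8-diol | CCCCCCCCCCC[C@H](O)CCC[C@@H](O)CC=C | intermediate
8 | tert-butyl 2-[(4R,6R)-6-(cyanomethyl)-2,2-dimethyl-1,3-dioxan-4-yl]acetate | N#CC[C@@H]1C[C@H](CC(=O)OC(C)(C)C)OC(C)(C)O1 | starting material
9 | tert-butyl 2-[(4R,6R)-6-{2-[(diisobutylalumanyl)imino]ethyl}-2,2-dimethyl-1,3-dioxan-4-yl]acetate | CC(C)C[Al](CC(C)C)N=CC[C@@H]1C[C@H](CC(=O)OC(C)(C)C)OC(C)(C)O1 | intermediate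
10 | tert-butyl 2-[(4R,6S)-2,2-dimethyl-6-(2-oxoethyl)-1,3-dioxan-4-yl]acetate | O=CC[C@@H]1C[C@H](CC(=O)OC(C)(C)C)OC(C)(C)O1 | intermediate
11 | bromomagnesium alkoxide of 12 (both carbinol epimers) | C=CC(O[Mg]Br)C[C@@H]1C[C@H](CC(=O)OC(C)(C)C)OC(C)(C)O1 | intermediate
12 | tert-butyl 2-[(4R,6R)-6-(2-hydroxybut-3-en-1-yl)-2,2-dimethyl-1,3-dioxan-4-yl]acetate (both carbinol epimers) | C=CC(O)C[C@@H]1C[C@H](CC(=O)OC(C)(C)C)OC(C)(C)O1 | intermediate
13 | tert-butyl 2-[(4R,6S)-2,2-dimethyl-6-(2-oxobut-3-en-1-yl)-1,3-dioxan-4-yl]acetate | C=CC(=O)C[C@@H]1C[C@H](CC(=O)OC(C)(C)C)OC(C)(C)O1 | intermediate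
14 | tert-butyl 2-[(4R,6S)-6-[(3E,6R,10S)-6,10-dihydroxy-2-oxohenicos-3-en-1-yl]-2,2-dimethyl-1,3-dioxan-4-yl]acetate | CCCCCCCCCCC[C@H](O)CCC[C@@H](O)C/C=C/C(=O)C[C@@H]1C[C@H](CC(=O)OC(C)(C)C)OC(C)(C)O1 | intermediate
15 | cyclic phenylboronate of 16 bridging the side-chain 4- and 6-oxygens (cis-4,6-disubstituted 2-phenyl-1,3,2-dioxaborinane) | CCCCCCCCCCC[C@H](O)CCC[C@@H]1C[C@H](CC(=O)C[C@@H]2C[C@H](CC(=O)OC(C)(C)C)OC(C)(C)O2)OB(c3ccccc3)O1 | intermediate
16 | tert-butyl 2-[(4R,6S)-2,2-dimethyl-6-[(4R,6R,10S)-4,6,10-trihydroxy-2-oxohenicosyl]-1,3-dioxan-4-yl]acetate | CCCCCCCCCCC[C@H](O)CCC[C@@H](O)C[C@@H](O)CC(=O)C[C@@H]1C[C@H](CC(=O)OC(C)(C)C)OC(C)(C)O1 | intermediate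
17 | diethylborinate of 16 at the side-chain 4-oxygen (boron chelated by the ketone) | CCCCCCCCCCC[C@H](O)CCC[C@@H](O)C[C@@H](OB(CC)CC)CC(=O)C[C@@H]1C[C@H](CC(=O)OC(C)(C)C)OC(C)(C)O1 | intermediate
18 | tert-butyl 2-[(4R,6R)-2,2-dimethyl-6-[(2R,4R,6R,10S)-2,4,6,10-tetrahydroxyhenicosyl]-1,3-dioxan-4-yl]acetate | CCCCCCCCCCC[C@H](O)CCC[C@@H](O)C[C@@H](O)C[C@@H](O)C[C@@H]1C[C@H](CC(=O)OC(C)(C)C)OC(C)(C)O1 | intermediate
19 | (3R,5R,7R,9R,11R,15S)-3,5,7,9,11,15-hexahydroxyhexacosanoic acid | CCCCCCCCCCC[C@H](O)CCC[C@@H](O)C[C@@H](O)C[C@@H](O)C[C@@H](O)C[C@@H](O)CC(=O)O | intermediate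
20 | (4R,6R)-4-hydroxy-6-[(2R,4R,6R,10S)-2,4,6,10-tetrahydroxyhenicosyl]tetrahydro-2H-pyran-2-one | CCCCCCCCCCC[C@H](O)CCC[C@@H](O)C[C@@H](O)C[C@@H](O)C[C@@H]1C[C@@H](O)CC(=O)O1 | intermediate
21 | pentakis(trifluoroacetate) of 20 | CCCCCCCCCCC[C@H](OC(=O)C(F)(F)F)CCC[C@@H](OC(=O)C(F)(F)F)C[C@@H](OC(=O)C(F)(F)F)C[C@@H](OC(=O)C(F)(F)F)C[C@@H]1C[C@@H](OC(=O)C(F)(F)F)CC(=O)O1 | intermediate
22 | tetrakis(trifluoroacetate) of 23 | CCCCCCCCCCC[C@H](OC(=O)C(F)(F)F)CCC[C@@H](OC(=O)C(F)(F)F)C[C@@H](OC(=O)C(F)(F)F)C[C@@H](OC(=O)C(F)(F)F)C[C@@H]1CC=CC(=O)O1 | intermediate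
23 | (6S)-6-[(2R,4R,6R,10S)-2,4,6,10-tetrahydroxyhenicosyl]-5,6-dihydro-2H-pyran-2-one | CCCCCCCCCCC[C@H](O)CCC[C@@H](O)C[C@@H](O)C[C@@H](O)C[C@@H]1CC=CC(=O)O1 | target

**Step count**
Total steps: 9 (steps 1 and 2 for the diol, steps 3 to 5 for the vinyl ketone, steps 6 to 9 after union).
Longest linear sequence: 7 steps (3, 4, 5, 6, 7, 8, 9).

**Steps most likely to fail**

Step 9. Lactonisation may be incomplete before acylation, triethylamine may react with the anhydride, and the freed C7 hydroxyl may add to C3 during methanolysis to give the bicyclic lactone. The fallback sets out from 18 and comes back at 23. Treat 18 with aqueous TFA only and isolate hydroxy lactone 20. Silylate all five hydroxyls with TBSOTf and 2,6-lutidine to give the pentakis(tert-butyldimethylsilyl) ether of 20 F1. Eliminate the C3 silyloxy group with DBU in CH2Cl2 to give the tetrakis(tert-butyldimethylsilyl) ether of 23 F2, in which O7 stays blocked. Remove the silyl groups with HF·pyridine in THF, which is acidic and avoids base, to reach 23.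

Step 7. The achiral amine/boronic acid system may react slowly, give poor syn/anti control, or trigger β-elimination of the C5 oxygen next to the ketone. The fallback sets out from 14 and comes back at 16. Run a catalyst-controlled conjugate borylation with B2pin2, CuCl (5 mol %), NaOtBu, MeOH and a Josiphos ligand, taking whichever ligand enantiomer a test run shows to give the C9 (R) boronate. This gives the β-boryl ketone tert-butyl 2-[(4R,6S)-6-[(4R,6R,10S)-6,10-dihydroxy-2-oxo-4-(4,4,5,5-tetramethyl-1,3,2-dioxaborolan-2-yl)henicosyl]-2,2-dimethyl-1,3-dioxan-4-yl]acetate F3. Oxidise the C–B bond with retention using NaBO3·4H2O in THF/H2O to obtain 16.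

Step 2. Rhodium and phosphite residues or dissolved CO may interfere with the allylborane, and the lactol may open too slowly at low temperature, so conversion or enantioselectivity may suffer. The fallback sets out from 3 and comes back at 7. Protect 3 with TBSCl and imidazole to give tert-butyldimethyl{[(4S)-pentadec-1-en-4-yl]oxy}silane F4. Hydroformylate it with Rh(acac)(CO)2 and BIPHEPHOS under CO/H2 and purify the open-chain aldehyde (5S)-5-[(tert-butyldimethylsilyl)oxy]hexadecanal F5. Allylborate F5 with (−)-Ipc2B(allyl) at −78 °C to give (4R,8S)-8-[(tert-butyldimethylsilyl)oxy]nonadec-1-en-4-ol F6. Desilylate with Bu4NF in THF to obtain 7.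

Further compounds
F1 | step 9 | pentakis(tert-butyldimethylsilyl) ether of 20 | CCCCCCCCCCC[C@H](O[Si](C)(C)C(C)(C)C)CCC[C@@H](O[Si](C)(C)C(C)(C)C)C[C@@H](O[Si](C)(C)C(C)(C)C)C[C@@H](O[Si](C)(C)C(C)(C)C)C[C@@H]1C[C@@H](O[Si](C)(C)C(C)(C)C)CC(=O)O1
F2 | step 9 | tetrakis(tert-butyldimethylsilyl) ether of 23 | CCCCCCCCCCC[C@H](O[Si](C)(C)C(C)(C)C)CCC[C@@H](O[Si](C)(C)C(C)(C)C)C[C@@H](O[Si](C)(C)C(C)(C)C)C[C@@H](O[Si](C)(C)C(C)(C)C)C[C@@H]1CC=CC(=O)O1
F3 | step 7 | tert-butyl 2-[(4R,6S)-6-[(4R,6R,10S)-6,10-dihydroxy-2-oxo-4-(4,4,5,5-tetramethyl-1,3,2-dioxaborolan-2-yl)henicosyl]-2,2-dimethyl-1,3-dioxan-4-yl]acetate | CCCCCCCCCCC[C@H](O)CCC[C@@H](O)C[C@@H](B1OC(C)(C)C(C)(C)O1)CC(=O)C[C@@H]2C[C@H](CC(=O)OC(C)(C)C)OC(C)(C)O2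
F4 | step 2 | tert-butyldimethyl{[(4S)-pentadec-1-en-4-yl]oxy}silane | CCCCCCCCCCC[C@H](O[Si](C)(C)C(C)(C)C)CC=C
F5 | step 2 | (5S)-5-[(tert-butyldimethylsilyl)oxy]hexadecanal | CCCCCCCCCCC[C@H](O[Si](C)(C)C(C)(C)C)CCCC=O
F6 | step 2 | (4R,8S)-8-[(tert-butyldimethylsilyl)oxy]nonadec-1-en-4-ol | CCCCCCCCCCC[C@H](O[Si](C)(C)C(C)(C)C)CCC[C@@H](O)CC=C
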